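**Plan**
- The retrosynthesis first removes the two masks (aryl silyl ether, ketone ketal), then cuts in one operation the bond from ring carbon C1 to the benzylic CH2 and the bond from C2 to its hydroxyl oxygen in the 2,4-dihydroxy-3-methoxyphenyl ring.
- This is possible because the chain-bearing C1 and the hydroxylated C2 are neighbours and C2 lies next to the C3 methoxy carbon: a 3-methoxyaryne (triple bond C1–C2) takes a carbon nucleophile at C1 and an electrophile at C2.
- The aryne precursor, a 2-iodoaryl triflate, comes from 2-methoxyresorcinol by iodination, site-selective silylation and triflation.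
- The nucleophile, a β-magnesioethyl ketal, comes from 4-(4-methoxyphenyl)butan-1-ol and acrolein by Grignard addition, oxidation, hydrobromination–ketalization and magnesium insertion.
- Forward, the two fragments are made separately and joined in step 9; ketal hydrolysis and desilylation finish the route. No ring is formed at any stage.
- The target is achiral; the one stereocentre met on the way (a racemic allylic carbinol) is oxidized away.

Key step: step 9

Remark on the chemistry: the ketone is carried as a 5,5-dimethyl-1,3-dioxane because the derived β-magnesioethyl ketal tolerates room temperature better than a dioxolane. In step 9 one equivalent of the Grignard reagent is spent on the iodine–magnesium exchange and returns as the recoverable alkyl iodide.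

**Route**

Step 1
Reactants: 1 2-methoxyresorcinol (2-methoxybenzene-1,3-diol)
Product: 2 4-iodo-2-methoxybenzene-1,3-diol
Conditions: I2 (1.0 equiv), NaHCO3, THF/H2O, 0 °C
Reagents that add atoms: iodine, II
Why: Electrophilic aromatic iodination of the symmetric, strongly activated resorcinol can only go to the equivalent positions 4 and 6, each ortho to one hydroxyl and para to the other, and with one equivalent of iodine at 0 °C the slightly deactivated monoiodide should not react on.

Step 2
Reactants: 2 4-iodo-2-methoxybenzene-1,3-diol
Product: 3 6-iodo-2-methoxy-3-[(triisopropylsilyl)oxy]phenol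
Conditions: TIPSCl (1.05 equiv), imidazole, CH2Cl2, 0 °C
Reagents that add atoms: chlorotriisopropylsilane, CC(C)[Si](Cl)(C(C)C)C(C)C
Why: Silylation of a phenol with a bulky trialkylsilyl chloride and imidazole is governed by steric access, so the silyl group should go to the hydroxyl whose only ortho neighbour is the methoxy group and leave the one wedged between methoxy and iodine free.

Step 3
Reactants: 3 6-iodo-2-methoxy-3-[(triisopropylsilyl)oxy]phenol
Product: 4 6-iodo-2-methoxy-3-[(triisopropylsilyl)oxy]phenyl trifluoromethanesulfonate
Conditions: Tf2O, pyridine, CH2Cl2, 0 °C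
Reagents that add atoms: trifluoromethanesulfonic anhydride, O=S(=O)(OS(=O)(=O)C(F)(F)F)C(F)(F)F
Why: Triflation of a phenol with triflic anhydride and pyridine works also for doubly ortho-substituted phenols and leaves the aryl iodide and the silyl ether untouched.

Step 4
Reactants: 5 4-(4-methoxyphenyl)butan-1-ol
Product: 6 1-(4-bromobutyl)-4-methoxybenzene
Conditions: CBr4, PPh3, CH2Cl2, 0 °C to rt
Reagents that add atoms: carbon tetrabromide, BrC(Br)(Br)Br
Why: The Appel reaction converts a primary alcohol into the bromide under neutral conditions by SN2 displacement of the oxyphosphonium group, with no effect on the anisole ring.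

Step 5
Reactants: 6 1-(4-bromobutyl)-4-methoxybenzene; 7 acrolein (prop-2-enal)
Product: 9 7-(4-methoxyphenyl)hept-1-en-3-ol (racemic), via 4-(4-methoxyphenyl)butylmagnesium bromide 8 (not isolated)
Conditions: Mg turnings, THF, rt to 40 °C; then 7, THF, −78 °C; aq NH4Cl
Reagents that add atoms: none
Why: Magnesium insertion into the primary bromide and Grignard 1,2-addition to the aldehyde carbon of acrolein at −78 °C give the secondary allylic alcohol, whose single stereocentre arises as a racemate and is removed by the oxidation in step 6.

Step 6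
Reactants: 9 7-(4-methoxyphenyl)hept-1-en-3-ol
Product: 10 7-(4-methoxyphenyl)hept-1-en-3-one
Conditions: Dess–Martin periodinane, CH2Cl2, 0 °C to rt; used without storage
Reagents that add atoms: none
Why: Dess–Martin oxidation turns the secondary allylic alcohol into the vinyl ketone at or below room temperature without base or strong acid, conditions under which the polymerization-prone enone survives long enough to be used directly.

Step 7
Reactants: 10 7-(4-methoxyphenyl)hept-1-en-3-one
Product: 12 2-(2-bromoethyl)-2-[4-(4-methoxyphenyl)butyl]-5,5-dimethyl-1,3-dioxane, via 1-bromo-7-(4-methoxyphenyl)heptan-3-one 11 (not isolated)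
Conditions: HBr (gas), CH2Cl2, 0 °C; then 2,2-dimethylpropane-1,3-diol, HC(OEt)3, TsOH·H2O (cat), rt
Reagents that add atoms: hydrogen bromide, Br; 2,2-dimethylpropane-1,3-diol, OCC(C)(C)CO
Why: Conjugate hydrobromination of the vinyl ketone followed in the same flask by acid-catalysed ketalization with the 1,3-diol, triethyl orthoformate taking up the water, is the standard preparation of β-bromoethyl ketals, and the ketal blocks the loss of HBr that the free β-bromo ketone would suffer.

Step 8
Reactants: 12 2-(2-bromoethyl)-2-[4-(4-methoxyphenyl)butyl]-5,5-dimethyl-1,3-dioxane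
Product: 13 (2-{2-[4-(4-methoxyphenyl)butyl]-5,5-dimethyl-1,3-dioxan-2-yl}ethyl)magnesium bromide
Conditions: Mg turnings (activated with a crystal of I2), THF, 25–35 °C; solution titrated and used directly
Reagents that add atoms: magnesium, [Mg]
Why: Magnesium insertion into a primary bromide gives the Grignard reagent, and β-magnesioethyl ketals of the 1,3-dioxane type are known homoenolate equivalents that stay intact in tetrahydrofuran at room temperature, where the five-membered dioxolane analogues begin to fragment.

Step 9
Reactants: 4 6-iodo-2-methoxy-3-[(triisopropylsilyl)oxy]phenyl trifluoromethanesulfonate; 13 (2-{2-[4-(4-methoxyphenyl)butyl]-5,5-dimethyl-1,3-dioxan-2-yl}ethyl)magnesium bromide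
Product: 18 2-methoxy-6-(2-{2-[4-(4-methoxyphenyl)butyl]-5,5-dimethyl-1,3-dioxan-2-yl}ethyl)-3-[(triisopropylsilyl)oxy]phenol, via 2-magnesiated aryl triflate 14 (not isolated), via 3-methoxy-4-silyloxybenzyne 15 (not isolated), via arylmagnesium adduct 16 (not isolated), via dimethyl arylboronate 17 (not isolated)
Conditions: 13 (2.3 equiv), THF, −78 °C, slow addition of 4, then −78 to 0 °C; B(OMe)3 (3 equiv), −78 °C to rt; 30% H2O2, aq NaHCO3, 0 °C to rt
Reagents that add atoms: hydrogen peroxide, OO
Why: One equivalent of Grignard reagent 13 exchanges the iodine of 4 for magnesium and leaves as the alkyl iodide, the 2-magnesiated triflate 14 expels MgBr(OTf) to give aryne 15 with its triple bond between the former C–I and C–OTf carbons, a second equivalent of 13 adds to 15 to give arylmagnesium 16, and 16 is borylated to 17 and oxidized with migration of the aryl group from boron to oxygen. The closest known reaction type is the carbomagnesiation of arynes released from 2-iodoaryl sulfonates by halogen–magnesium exchange with electrophilic trapping of the ortho-magnesiated adduct, joined to the borate–peroxide hydroxylation of arylmagnesium compounds. No ring is closed and no stereocentre is formed, the two new bonds being the aryl–CH2 bond and the aryl–O bond on neighbouring ring carbons. The step needs regioselective attack on the unsymmetrical aryne, and this is secured by the methoxy group on the carbon next to the former triflate carbon: its inductive pull distorts the triple bond so that the carbon remote from it is the more electrophilic one and the negative charge builds up beside the oxygen, where it is stabilized and chelated, while the other flank of the aryne carries only hydrogen. Borylation and oxidation replace magnesium by oxygen at the same carbon, so the hydroxyl returns to the position that the triflate left. Slow addition of 4 to an excess of 13 keeps the aryne from meeting its own adduct 16, and bicarbonate-buffered peroxide spares the aryl silyl ether and the ketal.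

Step 10
Reactants: 18 2-methoxy-6-(2-{2-[4-(4-methoxyphenyl)butyl]-5,5-dimethyl-1,3-dioxan-2-yl}ethyl)-3-[(triisopropylsilyl)oxy]phenol
Product: 19 1-{2-hydroxy-3-methoxy-4-[(triisopropylsilyl)oxy]phenyl}-7-(4-methoxyphenyl)heptan-3-one
Conditions: 2 M aq HCl, THF, rt to 40 °C
Reagents that add atoms: water, O
Why: Acid-catalysed ketal hydrolysis in aqueous tetrahydrofuran releases the ketone and the diol, dilute acid does not cleave the aryl triisopropylsilyl ether or the methyl ethers, and the absence of an alcohol cosolvent prevents the ortho-hydroxyl from being trapped as a mixed chroman ketal.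

Step 11
Reactants: 19 1-{2-hydroxy-3-methoxy-4-[(triisopropylsilyl)oxy]phenyl}-7-(4-methoxyphenyl)heptan-3-one
Product: 20 1-(2,4-dihydroxy-3-methoxyphenyl)-7-(4-methoxyphenyl)heptan-3-one
Conditions: TBAF, AcOH (1:1), THF, 0 °C
Reagents that add atoms: none
Why: Fluoride cleaves the aryl silicon–oxygen bond rapidly at 0 °C through a pentacoordinate silicate (silyl ether deprotection), and acetic acid buffering keeps the electron-rich keto phenol from base-induced aldol or oxidation side reactions.

**Compound list**

1 | 2-methoxyresorcinol (2-methoxybenzene-1,3-diol) | COc1c(O)cccc1O | starting material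
2 | 4-iodo-2-methoxybenzene-1,3-diol | COc1c(O)ccc(I)c1O | intermediate
3 | 6-iodo-2-methoxy-3-[(triisopropylsilyl)oxy]phenol | COc1c(O[Si](C(C)C)(C(C)C)C(C)C)ccc(I)c1O | intermediate
4 | 6-iodo-2-methoxy-3-[(triisopropylsilyl)oxy]phenyl trifluoromethanesulfonate | COc1c(O[Si](C(C)C)(C(C)C)C(C)C)ccc(I)c1OS(=O)(=O)C(F)(F)F | intermediate
5 | 4-(4-methoxyphenyl)butan-1-ol | COc1ccc(CCCCO)cc1 | starting material
6 | 1-(4-bromobutyl)-4-methoxybenzene | COc1ccc(CCCCBr)cc1 | intermediate
7 | acrolein (prop-2-enal) | C=CC=O | starting material
8 | [4-(4-methoxyphenyl)butyl]magnesium bromide | COc1ccc(CCCC[Mg]Br)cc1 | intermediate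
9 | 7-(4-methoxyphenyl)hept-1-en-3-ol (racemic) | COc1ccc(CCCCC(O)C=C)cc1 | intermediate
10 | 7-(4-methoxyphenyl)hept-1-en-3-one | COc1ccc(CCCCC(=O)C=C)cc1 | intermediate
11 | 1-bromo-7-(4-methoxyphenyl)heptan-3-one | COc1ccc(CCCCC(=O)CCBr)cc1 | intermediate
12 | 2-(2-bromoethyl)-2-[4-(4-methoxyphenyl)butyl]-5,5-dimethyl-1,3-dioxane | COc1ccc(CCCCC2(CCBr)OCC(C)(C)CO2)cc1 | intermediate
13 | (2-{2-[4-(4-methoxyphenyl)butyl]-5,5-dimethyl-1,3-dioxan-2-yl}ethyl)magnesium bromide | COc1ccc(CCCCC2(CC[Mg]Br)OCC(C)(C)CO2)cc1 | intermediate
14 | 6-(bromomagnesio)-2-methoxy-3-[(triisopropylsilyl)oxy]phenyl trifluoromethanesulfonate | COc1c(O[Si](C(C)C)(C(C)C)C(C)C)ccc([Mg]Br)c1OS(=O)(=O)C(F)(F)F | intermediate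
15 | 1,2-didehydro-3-methoxy-4-[(triisopropylsilyl)oxy]benzene (3-methoxy-4-silyloxybenzyne) | COC1=C(O[Si](C(C)C)(C(C)C)C(C)C)C=CC#C1 | intermediate
16 | [2-methoxy-6-(2-{2-[4-(4-methoxyphenyl)butyl]-5,5-dimethyl-1,3-dioxan-2-yl}ethyl)-3-[(triisopropylsilyl)oxy]phenyl]magnesium bromide | COc1ccc(CCCCC2(CCc3ccc(O[Si](C(C)C)(C(C)C)C(C)C)c(OC)c3[Mg]Br)OCC(C)(C)CO2)cc1 | intermediate
17 | dimethyl [2-methoxy-6-(2-{2-[4-(4-methoxyphenyl)butyl]-5,5-dimethyl-1,3-dioxan-2-yl}ethyl)-3-[(triisopropylsilyl)oxy]phenyl]boronate | COc1ccc(CCCCC2(CCc3ccc(O[Si](C(C)C)(C(C)C)C(C)C)c(OC)c3B(OC)OC)OCC(C)(C)CO2)cc1 | intermediate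
18 | 2-methoxy-6-(2-{2-[4-(4-methoxyphenyl)butyl]-5,5-dimethyl-1,3-dioxan-2-yl}ethyl)-3-[(triisopropylsilyl)oxy]phenol | COc1ccc(CCCCC2(CCc3ccc(O[Si](C(C)C)(C(C)C)C(C)C)c(OC)c3O)OCC(C)(C)CO2)cc1 | intermediate
19 | 1-{2-hydroxy-3-methoxy-4-[(triisopropylsilyl)oxy]phenyl}-7-(4-methoxyphenyl)heptan-3-one | COc1ccc(CCCCC(=O)CCc2ccc(O[Si](C(C)C)(C(C)C)C(C)C)c(OC)c2O)cc1 | intermediate
20 | 1-(2,4-dihydroxy-3-methoxyphenyl)-7-(4-methoxyphenyl)heptan-3-one | COc1ccc(CCCCC(=O)CCc2ccc(O)c(OC)c2O)cc1 | target

**Step count**

Total: 11 steps. Longest linear sequence: 8 steps (steps 4 to 11, from 4-(4-methoxyphenyl)butan-1-ol 5). The arene branch contributes steps 1 to 3 and joins at step 9.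

**Steps most likely to fail**

Step 9. The iodine–magnesium exchange with a primary alkylmagnesium may be slow next to attack of the Grignard reagent at the sulfonyl sulfur. The short-lived aryne may be consumed by its own arylmagnesium adduct instead of the chain reagent. Borylation of the doubly ortho-substituted arylmagnesium may stay incomplete, so that protonation replaces hydroxylation. The fallback gives up the aryne and makes the aryl–carbon bond by palladium catalysis at the iodine-bearing carbon, with the neighbouring hydroxyl left in place. It sets out from iodophenol 3 and vinyl ketone 10. A Heck reaction (Pd(OAc)2, P(o-tol)3, Et3N, MeCN, 80 °C) should give (E)-1-{2-hydroxy-3-methoxy-4-[(triisopropylsilyl)oxy]phenyl}-7-(4-methoxyphenyl)hept-1-en-3-one F1. Hydrogenation of its conjugated double bond (H2, Pd/C, EtOAc, rt) should give ketone 19, where the route is rejoined before the desilylation of step 11.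

Step 7. The vinyl ketone may oligomerize under hydrogen bromide, and the β-bromo ketone may lose HBr again during ketalization, so that the bromo ketal is reached only in part. The fallback avoids both the vinyl ketone and any β-bromo ketone by placing the bromine last. It sets out from bromide 6. Its Grignard reagent 8 is acylated with the Weinreb amide 3-(benzyloxy)-N-methoxy-N-methylpropanamide (CON(C)C(=O)CCOCc1ccccc1; THF, 0 °C) to give 1-(benzyloxy)-7-(4-methoxyphenyl)heptan-3-one F2. Ketalization (2,2-dimethylpropane-1,3-diol, HC(OEt)3, TsOH cat, CH2Cl2, rt) gives 2-[2-(benzyloxy)ethyl]-2-[4-(4-methoxyphenyl)butyl]-5,5-dimethyl-1,3-dioxane F3. Hydrogenolysis (H2, Pd/C, EtOAc with a trace of Et3N) gives 2-{2-[4-(4-methoxyphenyl)butyl]-5,5-dimethyl-1,3-dioxan-2-yl}ethan-1-ol F4. An Appel bromination buffered with imidazole (CBr4, PPh3, imidazole, CH2Cl2, 0 °C) returns to bromo ketal 12.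

Step 2. Silylation may occur at the more acidic, iodine-flanked hydroxyl or at both hydroxyls, eroding the site selectivity on which the triflate position depends. The fallback reverses the order of events, so that the selectivity rests on the directing effect of a free phenol in the iodination. It sets out from 2-methoxyresorcinol 1. Monosilylation (TIPSCl 1.0 equiv, imidazole, CH2Cl2, 0 °C) can give only one monoether, 2-methoxy-3-[(triisopropylsilyl)oxy]phenol F5, separated from diether and recovered diol. Iodination of its sodium phenoxide (NaH, then N-iodosuccinimide, toluene, 0 °C) should go to the position ortho to the phenoxide oxygen. That position is also para to the silyloxy group, whereas the other activated position is shielded by the silyl bulk. This gives iodophenol 3, where the route is rejoined.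

**Further compounds**

F1 | step 9 | (E)-1-{2-hydroxy-3-methoxy-4-[(triisopropylsilyl)oxy]phenyl}-7-(4-methoxyphenyl)hept-1-en-3-one | COc1ccc(CCCCC(=O)/C=C/c2ccc(O[Si](C(C)C)(C(C)C)C(C)C)c(OC)c2O)cc1
F2 | step 7 | 1-(benzyloxy)-7-(4-methoxyphenyl)heptan-3-one | COc1ccc(CCCCC(=O)CCOCc2ccccc2)cc1
F3 | step 7 | 2-[2-(benzyloxy)ethyl]-2-[4-(4-methoxyphenyl)butyl]-5,5-dimethyl-1,3-dioxane | COc1ccc(CCCCC2(CCOCc3ccccc3)OCC(C)(C)CO2)cc1
F4 | step 7 | 2-{2-[4-(4-methoxyphenyl)butyl]-5,5-dimethyl-1,3-dioxan-2-yl}ethan-1-ol | COc1ccc(CCCCC2(CCO)OCC(C)(C)CO2)cc1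
F5 | step 2 | 2-methoxy-3-[(triisopropylsilyl)oxy]phenol | COc1c(O)cccc1O[Si](C(C)C)(C(C)C)C(C)C
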